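**Retrosynthetic overview**
1. The C ring of the target is opened at O1–C2 to a (2R,3S)-trans-epoxy ketone whose 2'-phenol closes 6-endo at the benzylic carbon (inversion at C2, retention at C3, giving 2,3-trans).
2. The epoxy ketone is cut at C2–C3 by a catalytic asymmetric Darzens condensation of an aryl chloromethyl ketone with an aryl aldehyde; this sets both stereocentres.
3. Oxirane and pyranone are formed in the same flask: Darzens first, then acid-triggered MOM removal and ring closure.
4. The chloroketone comes from resorcinol by MOM protection and two successive directed ortho-lithiations (prenylation, then chloroacetylation with a Weinreb amide).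
5. The aldehyde comes from 4-hydroxybenzaldehyde by ortho C-prenylation and MOM protection; both benzene rings are bought.

Assumption: prenyl = 3-methylbut-2-en-1-yl, MOM = methoxymethyl; the hand of the cinchona catalyst in step 6 (quinine- or quinidine-derived pseudoenantiomer) is taken as the one that gives the (2R,3S)-epoxide, to be confirmed in a pilot run.

**Step 1**
Reactants: 1 resorcinol
Product: 2 1,3-bis(methoxymethoxy)benzene
Conditions: NaH (2.4 equiv), DMF, 0 °C; MOMCl (2.4 equiv), 0 °C → rt
Reagents that add atoms: chloromethyl methyl ether (MOMCl), COCCl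
Why: Williamson-type O-alkylation of the bis-phenoxide (MOM protection) gives ethers that direct the two lithiations and come off together in the last step.

**Step 2**
Reactants: 2 1,3-bis(methoxymethoxy)benzene; 3 prenyl bromide (1-bromo-3-methylbut-2-ene)
Product: 5 1,3-bis(methoxymethoxy)-2-(3-methylbut-2-en-1-yl)benzene, via 2-lithio-1,3-bis(methoxymethoxy)benzene 4 (not isolated)
Conditions: n-BuLi (1.1 equiv), THF, 0 °C → rt, 1 h; CuBr·SMe2 (5 mol%), 3 (1.2 equiv), −78 °C → rt
Reagents that add atoms: none
Why: Directed ortho-metalation removes the C2 proton flanked by both OMOM groups, and copper-catalysed SN2 allylation of the aryllithium with the primary allylic bromide gives the linear prenyl arene.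

**Step 3**
Reactants: 5 1,3-bis(methoxymethoxy)-2-(3-methylbut-2-en-1-yl)benzene; 6 2-chloro-N-methoxy-N-methylacetamide
Product: 8 2-chloro-1-[2,4-bis(methoxymethoxy)-3-(3-methylbut-2-en-1-yl)phenyl]ethan-1-one, via 4-lithio-1,3-bis(methoxymethoxy)-2-prenylbenzene 7 (not isolated)
Conditions: n-BuLi (1.15 equiv), TMEDA (1.2 equiv), THF, −20 → 0 °C, 1 h; 6 (1.3 equiv), −78 → −30 °C; sat. aq NH4Cl
Reagents that add atoms: none
Why: A second directed ortho-metalation (ortho to OMOM) followed by Weinreb amide acylation, where the chelated tetrahedral adduct stops at the ketone stage and the C–Cl bond survives at low temperature.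

**Step 4**
Reactants: 9 4-hydroxybenzaldehyde; 3 prenyl bromide (1-bromo-3-methylbut-2-ene)
Product: 10 4-hydroxy-3-(3-methylbut-2-en-1-yl)benzaldehyde
Conditions: KOH (1.1 equiv), H2O, 3 (1.0 equiv), rt, 24 h
Reagents that add atoms: none
Why: Ortho C-alkylation of the ambident phenoxide is favoured in water, which hydrogen-bonds the oxygen, and the para position is blocked by the formyl group (phenoxide C-prenylation, modest yield expected).

**Step 5**
Reactants: 10 4-hydroxy-3-(3-methylbut-2-en-1-yl)benzaldehyde
Product: 11 4-(methoxymethoxy)-3-(3-methylbut-2-en-1-yl)benzaldehyde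
Conditions: NaH (1.2 equiv), DMF, 0 °C; MOMCl (1.2 equiv), 0 °C → rt
Reagents that add atoms: chloromethyl methyl ether (MOMCl), COCCl
Why: MOM protection of the phenoxide (Williamson-type O-alkylation) restores the electrophilicity of the non-enolisable aldehyde and prevents O-alkylation by the chloroketone in step 6.

**Step 6**
Reactants: 8 2-chloro-1-[2,4-bis(methoxymethoxy)-3-(3-methylbut-2-en-1-yl)phenyl]ethan-1-one; 11 4-(methoxymethoxy)-3-(3-methylbut-2-en-1-yl)benzaldehyde
Product: 14 (2R,3R)-3,7-dihydroxy-2-[4-hydroxy-3-(3-methylbut-2-en-1-yl)phenyl]-8-(3-methylbut-2-en-1-yl)-2,3-dihydro-4H-chromen-4-one (3-hydroxyglabrol), via tris-MOM (2R,3S)-epoxy ketone 12 (not isolated), via triphenolic (2R,3S)-epoxy ketone 13 (not isolated)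
Conditions: N-benzylcupreinium- or N-benzylcupreidinium-type bromide (6'-OH cinchona phase-transfer catalyst, 10 mol%, the pseudoenantiomer that gives (2R,3S)-12), LiOH·H2O (2 equiv), CH2Cl2, 0 °C, 48 h; then MeOH, conc. HCl (to ca. 2 M), 40 °C, 3 h, same flask
Reagents that add atoms: none
Why: Proposed new method: the chiral ammonium enolate of 8 adds to 11 and the anti-chlorohydrin alkoxide closes by internal SN2 to the trans-epoxide, the ion-paired catalyst choosing the aldehyde face so that C-alpha is R and C-beta is S; acid then removes the MOM groups and the freed 2'-phenol opens the protonated oxirane 6-endo at the benzylic carbon (activated by the para-oxygenated aryl) with inversion at C2 and retention at C3, giving the 2,3-trans (2R,3R) product, and the prenyl alkenes are never exposed to an oxidant; the closest known reactions are the phase-transfer asymmetric Darzens condensation of phenacyl chlorides with aldehydes and the acid-mediated deprotection and cyclisation of 2'-OMOM chalcone epoxides to trans-dihydroflavonols.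

**Compound list**
1 | resorcinol | Oc1cccc(O)c1 | starting material
2 | 1,3-bis(methoxymethoxy)benzene | COCOc1cccc(OCOC)c1 | intermediate
3 | prenyl bromide (1-bromo-3-methylbut-2-ene) | CC(C)=CCBr | starting material
4 | 2-lithio-1,3-bis(methoxymethoxy)benzene | [Li]c1c(OCOC)cccc1OCOC | intermediate
5 | 1,3-bis(methoxymethoxy)-2-(3-methylbut-2-en-1-yl)benzene | COCOc1cccc(OCOC)c1CC=C(C)C | intermediate
6 | 2-chloro-N-methoxy-N-methylacetamide | CON(C)C(=O)CCl | starting material
7 | 4-lithio-1,3-bis(methoxymethoxy)-2-(3-methylbut-2-en-1-yl)benzene | [Li]c1ccc(OCOC)c(CC=C(C)C)c1OCOC | intermediate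
8 | 2-chloro-1-[2,4-bis(methoxymethoxy)-3-(3-methylbut-2-en-1-yl)phenyl]ethan-1-one | O=C(CCl)c1ccc(OCOC)c(CC=C(C)C)c1OCOC | intermediate
9 | 4-hydroxybenzaldehyde | O=Cc1ccc(O)cc1 | starting material
10 | 4-hydroxy-3-(3-methylbut-2-en-1-yl)benzaldehyde | CC(C)=CCc1cc(C=O)ccc1O | intermediate
11 | 4-(methoxymethoxy)-3-(3-methylbut-2-en-1-yl)benzaldehyde | COCOc1ccc(C=O)cc1CC=C(C)C | intermediate
12 | [2,4-bis(methoxymethoxy)-3-(3-methylbut-2-en-1-yl)phenyl]{(2R,3S)-3-[4-(methoxymethoxy)-3-(3-methylbut-2-en-1-yl)phenyl]oxiran-2-yl}methanone | O=C(c1ccc(OCOC)c(CC=C(C)C)c1OCOC)[C@@H]1O[C@H]1c1ccc(OCOC)c(CC=C(C)C)c1 | intermediate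
13 | [2,4-dihydroxy-3-(3-methylbut-2-en-1-yl)phenyl]{(2R,3S)-3-[4-hydroxy-3-(3-methylbut-2-en-1-yl)phenyl]oxiran-2-yl}methanone | O=C(c1ccc(O)c(CC=C(C)C)c1O)[C@@H]1O[C@H]1c1ccc(O)c(CC=C(C)C)c1 | intermediate
14 | 3-hydroxyglabrol, (2R,3R)-3,7-dihydroxy-2-[4-hydroxy-3-(3-methylbut-2-en-1-yl)phenyl]-8-(3-methylbut-2-en-1-yl)-2,3-dihydro-4H-chromen-4-one | CC(C)=CCc1cc([C@H]2Oc3c(ccc(O)c3CC=C(C)C)C(=O)[C@@H]2O)ccc1O | target

**Totals**
Total step count: 6. Longest linear sequence: 4 (steps 1, 2, 3, 6).

**Steps most likely to fail**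

Step 6. The enantioselectivity of the Darzens stage with an electron-rich aldehyde is uncertain, and the acid stage can give some cis isomer or chroman by-products; a modest ee can be raised by recrystallising 14. The fallback sets out from 8 and comes back to the route at 12. Chloroketone 8 is heated with PPh3 in toluene at 60 °C to give {2-[2,4-bis(methoxymethoxy)-3-prenylphenyl]-2-oxoethyl}triphenylphosphonium chloride F1. Aqueous NaOH in CH2Cl2 converts it into the keto-stabilised ylide 1-[2,4-bis(methoxymethoxy)-3-prenylphenyl]-2-(triphenylphosphoranylidene)ethanone F2. A Wittig reaction of the ylide and aldehyde 11 in toluene at 90 °C gives the (E)-chalcone (E)-1-[2,4-bis(methoxymethoxy)-3-prenylphenyl]-3-[4-(methoxymethoxy)-3-prenylphenyl]prop-2-en-1-one F3. Juliá–Colonna epoxidation (poly-L-leucine, urea–hydrogen peroxide, DBU, THF, rt) attacks only the electron-poor enone and delivers 12 as the (2R,3S) isomer. This is then treated with HCl in MeOH as in the second stage of step 6.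

Step 3. n-BuLi may remove a benzylic-allylic proton of the prenyl CH2 instead of the ring proton. The fallback sets out from 2 and comes back to the route at 7, fixing the site of metalation with a bromine. NBS in MeCN at 0 °C brominates 2 para to one OMOM group to give 1-bromo-2,4-bis(methoxymethoxy)benzene F4. LDA in THF at −78 °C removes the proton between the two OMOM groups to give (3-bromo-2,6-bis(methoxymethoxy)phenyl)lithium F5. Copper-catalysed allylation of this species with 3 gives 1-bromo-2,4-bis(methoxymethoxy)-3-prenylbenzene F6. Bromine–lithium exchange with n-BuLi in THF at −78 °C, which is much faster than any deprotonation, then gives aryllithium 7, quenched with 6 as in step 3.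

Step 4. O-alkylation and double alkylation compete, so the yield is low. The fallback sets out from 9 and comes back to the route at 10. Phenol 9 is O-alkylated with 3-chloro-3-methylbut-1-yne (K2CO3, KI, CuI cat., acetone, 60 °C) to give 4-[(2-methylbut-3-yn-2-yl)oxy]benzaldehyde F7. Lindlar semi-hydrogenation (H2, Pd/CaCO3/Pb, quinoline, EtOAc) gives 4-[(2-methylbut-3-en-2-yl)oxy]benzaldehyde F8. An aromatic Claisen rearrangement (N,N-diethylaniline, 130 °C) moves the 1,1-dimethylallyl group to the only free ortho-type position with allylic transposition and gives 10.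

**Further compounds**
F1 | step 6 | {2-[2,4-bis(methoxymethoxy)-3-(3-methylbut-2-en-1-yl)phenyl]-2-oxoethyl}triphenylphosphonium chloride | [Cl-].O=C(C[P+](c1ccccc1)(c1ccccc1)c1ccccc1)c1ccc(OCOC)c(CC=C(C)C)c1OCOC
F2 | step 6 | 1-[2,4-bis(methoxymethoxy)-3-(3-methylbut-2-en-1-yl)phenyl]-2-(triphenylphosphoranylidene)ethan-1-one | O=C(C=P(c1ccccc1)(c1ccccc1)c1ccccc1)c1ccc(OCOC)c(CC=C(C)C)c1OCOC
F3 | step 6 | (E)-1-[2,4-bis(methoxymethoxy)-3-(3-methylbut-2-en-1-yl)phenyl]-3-[4-(methoxymethoxy)-3-(3-methylbut-2-en-1-yl)phenyl]prop-2-en-1-one | O=C(/C=C/c1ccc(OCOC)c(CC=C(C)C)c1)c1ccc(OCOC)c(CC=C(C)C)c1OCOC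
F4 | step 3 | 1-bromo-2,4-bis(methoxymethoxy)benzene | COCOc1ccc(Br)c(OCOC)c1
F5 | step 3 | (3-bromo-2,6-bis(methoxymethoxy)phenyl)lithium | [Li]c1c(OCOC)ccc(Br)c1OCOC
F6 | step 3 | 1-bromo-2,4-bis(methoxymethoxy)-3-(3-methylbut-2-en-1-yl)benzene | COCOc1ccc(Br)c(OCOC)c1CC=C(C)C
F7 | step 4 | 4-[(2-methylbut-3-yn-2-yl)oxy]benzaldehyde | O=Cc1ccc(OC(C)(C)C#C)cc1
F8 | step 4 | 4-[(2-methylbut-3-en-2-yl)oxy]benzaldehyde | O=Cc1ccc(OC(C)(C)C=C)cc1
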